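With the ring numbered C1 (ketone), C2 (bearing C7H2O), C3 (=CH), C4 (O-tiglate), C5 (isopropyl), C6 (O-acetate), everything rests on cutting the C2=C3 enone double bond of the cyclohexenone ring: a trisubstituted olefin between the C1 ketone and the allylic C4 ester is the imprint of ring-closing olefin metathesis. In one operation the key step closes the six-membered ring and delivers the target from an acyclic, fully acylated octa-1,7-dien-3-one (2-substituted enone terminus at C1/C2, vinyl group on C4) that already carries all three stereocentres, set by an Evans syn-aldol (C5, C6) and an Evans–Tishchenko reduction (C4, which also installs the C6 acetate).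

Key step: step 11

Remark: both 2-methylbut-2-enoyl groups are read from the SMILES as E (tiglates); the C1–C7 numbering above is used in the Why lines.

Step 1
Reactants: 1 (4R)-4-benzyl-3-(3-methylbutanoyl)-1,3-oxazolidin-2-one; 2 2-[(tert-butyldimethylsilyl)oxy]acetaldehyde
Product: 4 (4R)-4-benzyl-3-[(2R,3R)-4-[(tert-butyldimethylsilyl)oxy]-3-hydroxy-2-(propan-2-yl)butanoyl]-1,3-oxazolidin-2-one, via Z-dibutylboron enolate 3 (not isolated)
Conditions: Bu2BOTf, iPr2NEt, CH2Cl2, 0 °C; then 2, −78 → 0 °C; pH 7 buffer, MeOH, H2O2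
Reagents that add atoms: none
Why: Evans boron aldol reaction: the Z-enolate 3 adds to the aldehyde through a closed chair transition state in which the benzyl group of the auxiliary blocks one enolate face, which should set C5 and C6 as the 2R,3R syn pair.

Step 2
Reactants: 4
Product: 5 (2R,3R)-4-[(tert-butyldimethylsilyl)oxy]-3-hydroxy-N-methoxy-N-methyl-2-(propan-2-yl)butanamide
Conditions: MeONHMe·HCl, AlMe3, CH2Cl2, −10 → 0 °C
Reagents that add atoms: N,O-dimethylhydroxylamine hydrochloride, CNOC.Cl
Why: Weinreb transamidation: the aluminium amide made in the flask is delivered by the free β-hydroxyl to the exocyclic imide carbonyl and releases the auxiliary without touching either stereocentre.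

Step 3
Reactants: 5
Product: 6 (4R,5R)-6-[(tert-butyldimethylsilyl)oxy]-5-hydroxy-4-(propan-2-yl)hex-1-en-3-one
Conditions: CH2=CHMgBr (3 equiv), THF, −78 → 0 °C; inverse quench into cold 1 M HCl
Reagents that add atoms: vinylmagnesium bromide, C=C[Mg]Br
Why: Weinreb ketone synthesis: the magnesium-chelated tetrahedral intermediate survives until the acidic inverse quench, which prevents over-addition and conjugate addition of the released amine to the vinyl ketone.

Step 4
Reactants: 6
Product: 7 (2R,3S,4S)-1-[(tert-butyldimethylsilyl)oxy]-4-hydroxy-3-(propan-2-yl)hex-5-en-2-yl acetate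
Conditions: SmI2 (0.3 equiv, premixed with CH3CHO), CH3CHO (8 equiv), THF, −10 °C
Reagents that add atoms: acetaldehyde, CC=O
Why: Evans–Tishchenko reduction: the samarium-bound hemiacetal formed from the C6 hydroxyl and acetaldehyde transfers hydride intramolecularly through a six-membered chair, which should set C4 (S) 1,3-anti to C6 and leave the acetate on the C6 oxygen in the same operation.

Step 5
Reactants: 7
Product: 8 (3S,4S,5R)-5-acetoxy-6-[(tert-butyldimethylsilyl)oxy]-4-(propan-2-yl)hex-1-en-3-yl (2E)-2-methylbut-2-enoate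
Conditions: tigloyl chloride, pyridine, DMAP (cat.), CH2Cl2, 0 °C → rt
Reagents that add atoms: tigloyl chloride, C/C=C(\C)C(Cl)=O
Why: DMAP-catalysed acylation of the free allylic hydroxyl, which should outrun 1,3-acetyl migration; the E geometry of the tiglate is the stable one and is kept.

Step 6
Reactants: 8
Product: 9 (3S,4S,5R)-5-acetoxy-6-hydroxy-4-(propan-2-yl)hex-1-en-3-yl (2E)-2-methylbut-2-enoate
Conditions: HF·pyridine, pyridine, THF, 0 °C → rt
Reagents that add atoms: none
Why: Fluoride-mediated desilylation of the primary silyl ether under buffered, weakly acidic conditions that spare both esters and disfavour acetyl migration to the new primary hydroxyl.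

Step 7
Reactants: 9
Product: 10 (3S,4S,5R)-5-acetoxy-6-oxo-4-(propan-2-yl)hex-1-en-3-yl (2E)-2-methylbut-2-enoate
Conditions: Dess–Martin periodinane, CH2Cl2, 0 °C → rt; used without chromatography
Reagents that add atoms: none
Why: Dess–Martin oxidation of the primary alcohol under non-basic conditions, so the epimerisable α-acetoxy aldehyde centre (C6) should be preserved.

Step 8
Reactants: 11 2-bromoprop-2-en-1-ol
Product: 12 2-bromoprop-2-en-1-yl (2E)-2-methylbut-2-enoate
Conditions: tigloyl chloride, Et3N, DMAP (cat.), CH2Cl2, 0 °C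
Reagents that add atoms: tigloyl chloride, C/C=C(\C)C(Cl)=O
Why: Esterification of a primary allylic alcohol with an acid chloride gives the C2/C7 fragment with its tiglate already in place.

Step 9
Reactants: 10; 12
Product: 14 (3RS,4R,5S,6S)-4-acetoxy-3-hydroxy-2-({[(2E)-2-methylbut-2-enoyl]oxy}methyl)-5-(propan-2-yl)octa-1,7-dien-6-yl (2E)-2-methylbut-2-enoate, via alkenylchromium reagent 13 (not isolated)
Conditions: CrCl2 (4 equiv), NiCl2 (2 mol %), DMF, rt
Reagents that add atoms: none
Why: Nozaki–Hiyama–Kishi coupling: nickel-catalysed activation of the alkenyl bromide and transmetalation give alkenylchromium 13 (trivalent chromium), which should add chemoselectively to the aldehyde in the presence of three esters; the new carbinol forms as an epimer mixture that is erased in step 10.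

Step 10
Reactants: 14
Product: 15 (4R,5S,6S)-4-acetoxy-2-({[(2E)-2-methylbut-2-enoyl]oxy}methyl)-3-oxo-5-(propan-2-yl)octa-1,7-dien-6-yl (2E)-2-methylbut-2-enoate
Conditions: Dess–Martin periodinane, CH2Cl2, rt
Reagents that add atoms: none
Why: Dess–Martin oxidation of the secondary allylic alcohol converges both carbinol epimers on one α-methylene ketone under non-basic conditions that should not epimerise the α-acetoxy centre.

Step 11
Reactants: 15
Product: 16 (4S,5S,6R)-6-acetoxy-4-{[(2E)-2-methylbut-2-enoyl]oxy}-2-({[(2E)-2-methylbut-2-enoyl]oxy}methyl)-5-(propan-2-yl)cyclohex-2-en-1-one (CNP0218511.1)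
Conditions: second-generation Grubbs catalyst (10 mol %), 1,4-benzoquinone (20 mol %), toluene (0.005 M), 80 °C
Reagents that add atoms: none
Why: Ring-closing olefin metathesis: the ruthenium alkylidene loads on the monosubstituted C3 vinyl group, adds in a [2+2] sense across the 1,1-disubstituted enone olefin at C2, and the ruthenacyclobutane cycloreverts to the C2=C3 bond with loss of ethene. The closest known reaction type is ring-closing metathesis of 2-substituted octa-1,7-dien-3-ones to 2-substituted cyclohex-2-enones. The six-membered carbocycle C1–C6 is closed head to head between the two olefin carbons that stay in the product, both terminal methylene carbons being expelled. No stereocentre is formed; C4, C5 and C6 are carried through unchanged because the conditions are neutral. The step needs chemoselectivity for the gem-disubstituted enone olefin over the two trisubstituted tiglate olefins (closure of the C4 tiglate onto C3 would give a butenolide) and for ring closure over dimerisation; the lower metathesis reactivity of trisubstituted α-methyl enoates, the favourable six-ring closure and high dilution should secure it, and 1,4-benzoquinone suppresses olefin migration by ruthenium hydrides.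

Compound list
1 | (4R)-4-benzyl-3-(3-methylbutanoyl)-1,3-oxazolidin-2-one | CC(C)CC(=O)N1[C@H](Cc2ccccc2)COC1=O | starting material
2 | 2-[(tert-butyldimethylsilyl)oxy]acetaldehyde | O=CCO[Si](C)(C)C(C)(C)C | starting material
3 | Z-dibutylboron enolate of 1 (not isolated) | CC(C)/C=C(\OB(CCCC)CCCC)N1[C@H](Cc2ccccc2)COC1=O | intermediate
4 | (4R)-4-benzyl-3-[(2R,3R)-4-[(tert-butyldimethylsilyl)oxy]-3-hydroxy-2-(propan-2-yl)butanoyl]-1,3-oxazolidin-2-one | O=C1OC[C@@H](Cc2ccccc2)N1C(=O)[C@H](C(C)C)[C@@H](O)CO[Si](C)(C)C(C)(C)C | intermediate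
5 | (2R,3R)-4-[(tert-butyldimethylsilyl)oxy]-3-hydroxy-N-methoxy-N-methyl-2-(propan-2-yl)butanamide | CON(C)C(=O)[C@H](C(C)C)[C@@H](O)CO[Si](C)(C)C(C)(C)C | intermediate
6 | (4R,5R)-6-[(tert-butyldimethylsilyl)oxy]-5-hydroxy-4-(propan-2-yl)hex-1-en-3-one | C=CC(=O)[C@H](C(C)C)[C@@H](O)CO[Si](C)(C)C(C)(C)C | intermediate
7 | (2R,3S,4S)-1-[(tert-butyldimethylsilyl)oxy]-4-hydroxy-3-(propan-2-yl)hex-5-en-2-yl acetate | C=C[C@H](O)[C@H](C(C)C)[C@@H](OC(C)=O)CO[Si](C)(C)C(C)(C)C | intermediate
8 | (3S,4S,5R)-5-acetoxy-6-[(tert-butyldimethylsilyl)oxy]-4-(propan-2-yl)hex-1-en-3-yl (2E)-2-methylbut-2-enoate | C=C[C@H](OC(=O)/C(C)=C/C)[C@H](C(C)C)[C@@H](OC(C)=O)CO[Si](C)(C)C(C)(C)C | intermediate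
9 | (3S,4S,5R)-5-acetoxy-6-hydroxy-4-(propan-2-yl)hex-1-en-3-yl (2E)-2-methylbut-2-enoate | C=C[C@H](OC(=O)/C(C)=C/C)[C@H](C(C)C)[C@@H](OC(C)=O)CO | intermediate
10 | (3S,4S,5R)-5-acetoxy-6-oxo-4-(propan-2-yl)hex-1-en-3-yl (2E)-2-methylbut-2-enoate | C=C[C@H](OC(=O)/C(C)=C/C)[C@H](C(C)C)[C@@H](OC(C)=O)C=O | intermediate
11 | 2-bromoprop-2-en-1-ol | C=C(Br)CO | starting material
12 | 2-bromoprop-2-en-1-yl (2E)-2-methylbut-2-enoate | C/C=C(\C)C(=O)OCC(Br)=C | intermediate
13 | dichloro{3-[(2E)-2-methylbut-2-enoyloxy]prop-1-en-2-yl}chromium, trivalent chromium (not isolated) | C/C=C(\C)C(=O)OCC(=C)[Cr](Cl)Cl | intermediate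
14 | (3RS,4R,5S,6S)-4-acetoxy-3-hydroxy-2-({[(2E)-2-methylbut-2-enoyl]oxy}methyl)-5-(propan-2-yl)octa-1,7-dien-6-yl (2E)-2-methylbut-2-enoate | C=C[C@H](OC(=O)/C(C)=C/C)[C@H](C(C)C)[C@@H](OC(C)=O)C(O)C(=C)COC(=O)/C(C)=C/C | intermediate
15 | (4R,5S,6S)-4-acetoxy-2-({[(2E)-2-methylbut-2-enoyl]oxy}methyl)-3-oxo-5-(propan-2-yl)octa-1,7-dien-6-yl (2E)-2-methylbut-2-enoate | C=C[C@H](OC(=O)/C(C)=C/C)[C@H](C(C)C)[C@@H](OC(C)=O)C(=O)C(=C)COC(=O)/C(C)=C/C | intermediate
16 | (4S,5S,6R)-6-acetoxy-4-{[(2E)-2-methylbut-2-enoyl]oxy}-2-({[(2E)-2-methylbut-2-enoyl]oxy}methyl)-5-(propan-2-yl)cyclohex-2-en-1-one | C/C=C(\C)C(=O)OCC1=C[C@H](OC(=O)/C(C)=C/C)[C@H](C(C)C)[C@@H](OC(C)=O)C1=O | target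

Total step count: 11. Longest linear sequence: 10 steps (steps 1–7, 9, 10, 11).

Steps most likely to fail

1. Step 11 (ring-closing metathesis). The electron-poor gem-disubstituted enone olefin may engage the ruthenium carbene too slowly, so that dimerisation through the vinyl group or ring closure onto the C4 tiglate olefin competes. Fallback, setting out from 14 and returning at 16: the ring is closed one oxidation level earlier. Metathesis of allylic alcohol 14 under the conditions of step 11, where the 1,1-disubstituted olefin is an electron-richer allylic alcohol olefin, should give cyclohexenol F1. Dess–Martin oxidation of cyclohexenol F1 then gives 16.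

2. Step 4 (Evans–Tishchenko reduction). Single-electron reduction, conjugate addition or polymerisation of the terminal vinyl ketone, or retro-aldol cleavage, may outrun hemiacetal formation and hydride transfer. Fallback, setting out from 5 and returning at 7: (E)-prop-1-enyllithium (from (E)-1-bromoprop-1-ene and t-BuLi, THF, −78 °C) is added to Weinreb amide 5 to give propenyl ketone F2, a β-substituted enone that is a much poorer conjugate acceptor. Evans–Tishchenko reduction of propenyl ketone F2 (SmI2, CH3CHO, THF, −10 °C) should give propenyl carbinol acetate F3. Cross-metathesis of propenyl carbinol acetate F3 with ethene (second-generation Grubbs catalyst, ethene atmosphere, CH2Cl2) trims the propenyl group back to vinyl and gives 7.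

3. Step 9 (Nozaki–Hiyama–Kishi coupling). The tiglate may be lost by β-elimination from the alkenylnickel or alkenylchromium intermediate (allene formation), or nickel may insert into the allylic C–O bond, so that the bromide is consumed before carbonyl addition. Fallback, setting out from 10 and 11 and returning at 14: the ester is introduced after the coupling. Silylation of 11 (TBSCl, imidazole, CH2Cl2) gives silyl ether F4. Coupling of silyl ether F4 with aldehyde 10 under the same CrCl2/NiCl2 conditions should give coupling product F5. HF·pyridine removes the silyl group to give diol F6. The primary allylic hydroxyl of diol F6 is then acylated selectively (tigloyl chloride, 2,4,6-collidine, CH2Cl2, −40 °C) to give 14.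

Further compounds
F1 | step 11 | (1RS,4S,5S,6R)-6-acetoxy-4-{[(2E)-2-methylbut-2-enoyl]oxy}-2-({[(2E)-2-methylbut-2-enoyl]oxy}methyl)-5-(propan-2-yl)cyclohex-2-en-1-ol | C/C=C(\C)C(=O)OCC1=C[C@H](OC(=O)/C(C)=C/C)[C@H](C(C)C)[C@@H](OC(C)=O)C1O
F2 | step 4 | (2E,5R,6R)-7-[(tert-butyldimethylsilyl)oxy]-6-hydroxy-5-(propan-2-yl)hept-2-en-4-one | C/C=C/C(=O)[C@H](C(C)C)[C@@H](O)CO[Si](C)(C)C(C)(C)C
F3 | step 4 | (2R,3S,4S,5E)-1-[(tert-butyldimethylsilyl)oxy]-4-hydroxy-3-(propan-2-yl)hept-5-en-2-yl acetate | C/C=C/[C@H](O)[C@H](C(C)C)[C@@H](OC(C)=O)CO[Si](C)(C)C(C)(C)C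
F4 | step 9 | [(2-bromoprop-2-en-1-yl)oxy](tert-butyl)dimethylsilane | C=C(Br)CO[Si](C)(C)C(C)(C)C
F5 | step 9 | (3RS,4R,5S,6S)-4-acetoxy-2-{[(tert-butyldimethylsilyl)oxy]methyl}-3-hydroxy-5-(propan-2-yl)octa-1,7-dien-6-yl (2E)-2-methylbut-2-enoate | C=C[C@H](OC(=O)/C(C)=C/C)[C@H](C(C)C)[C@@H](OC(C)=O)C(O)C(=C)CO[Si](C)(C)C(C)(C)C
F6 | step 9 | (3RS,4R,5S,6S)-4-acetoxy-3-hydroxy-2-(hydroxymethyl)-5-(propan-2-yl)octa-1,7-dien-6-yl (2E)-2-methylbut-2-enoate | C=C[C@H](OC(=O)/C(C)=C/C)[C@H](C(C)C)[C@@H](OC(C)=O)C(O)C(=C)CO
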